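**Retrosynthetic overview**
1. Last bond, C3–CH2CO2H: the acid comes from a 3-hydroxy-1,2-dioxolane (the cyclic form of a β-hydroperoxy ketone) by peroxycarbenium substitution with an acetic acid ketene acetal.
2. The tertiary C5–OOH centre comes from a 2,2,4-trisubstituted oxetane opened by H2O2 with inversion; the oxetane comes from a tertiary/secondary 1,3-diol.
3. Key disconnection, C5–C1': light-driven decarboxylative radical addition of the C20 side-chain acid to (R)-2-tert-butyl-6-methyl-1,3-dioxin-4-one, which sets the quaternary carbinol centre through the acetal centre.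
4. Side-chain acid: two copper-catalysed Grignard openings of (R)- then (S)-β-butyrolactone, with a decarboxylative iodination between them.
5. Ring order: 1,3-dioxan-4-one acetal (temporary), then oxetane (temporary), then the 1,2-dioxolane.

Assumption: ring atoms are O1, O2, C3 (bears CH2CO2H), C4, C5 and side-chain atoms are C1'–C12' outward from C5; (R)- and (S)-β-butyrolactone, (R)-3-hydroxybutanoic acid and (8-bromooctyl)benzene are purchased.

**Step 1**
Reactants: 1 (8-bromooctyl)benzene; 2 (R)-β-butyrolactone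
Product: 4 (3R)-3-methyl-11-phenylundecanoic acid, via Grignard reagent 3 (not isolated)
Conditions: Mg, THF, 45 °C; then 2, CuBr·SMe2 (5 mol %), THF/Me2S, −30 °C; aq. HCl
Reagents that add atoms: magnesium, [Mg] (retained in 3 only)
Why: Grignard formation followed by copper-catalysed SN2 alkyl–oxygen ring-opening of the β-lactone, which inverts C4 of the lactone cleanly, so the bought centre becomes the (R)-methyl-branched centre that ends as C4'.

**Step 2**
Reactants: 4 (3R)-3-methyl-11-phenylundecanoic acid
Product: 5 [(9R)-10-iodo-9-methyldecyl]benzene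
Conditions: PhI(OAc)2, I2, cyclohexane, hν (tungsten lamp), 80 °C
Reagents that add atoms: iodine, II
Why: Suárez decarboxylative iodination (a Hunsdiecker-type radical chain through the acyl hypoiodite) removes the carboxyl carbon, and the stereocentre, being β to the radical, is not touched.

**Step 3**
Reactants: 5 [(9R)-10-iodo-9-methyldecyl]benzene; 6 (S)-β-butyrolactone
Product: 8 (3S,5R)-3,5-dimethyl-13-phenyltridecanoic acid, via Grignard reagent 7 (not isolated)
Conditions: Mg, Et2O, 35 °C; then 6, CuBr·SMe2 (5 mol %), THF/Me2S, −30 °C; aq. HCl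
Reagents that add atoms: magnesium, [Mg] (retained in 7 only)
Why: the same copper-catalysed SN2 β-lactone opening with inversion installs the second methyl-branched centre (S, later C2') anti to the first, directly from the second bought lactone.

**Step 4**
Reactants: 9 (R)-3-hydroxybutanoic acid
Product: 10 (2R,6R)-2-tert-butyl-6-methyl-1,3-dioxan-4-one
Conditions: t-BuCHO, p-toluenesulfonic acid (cat.), CH2Cl2, reflux, water separator; recrystallisation
Reagents that add atoms: pivalaldehyde, CC(C)(C)C=O
Why: acid-catalysed acetalisation under thermodynamic control gives the cis-dioxanone with both substituents equatorial, so the new acetal centre (2R) is set by the bought carbinol centre.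

**Step 5**
Reactants: 10 (2R,6R)-2-tert-butyl-6-methyl-1,3-dioxan-4-one
Product: 12 (2R)-2-tert-butyl-6-methyl-4H-1,3-dioxin-4-one, via bromo dioxanone 11 (not isolated)
Conditions: NBS, azobisisobutyronitrile (cat.), CCl4, reflux; then Et3N, 0 °C
Reagents that add atoms: N-bromosuccinimide, O=C1CCC(=O)N1Br (bromine retained in 11 only)
Why: radical bromination at the tertiary α-oxy C6–H and dehydrobromination give the enol ether; the original centre is erased, but the acetal centre it created is untouched and carries the stereochemical information (self-regeneration of stereocentres).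

**Step 6 (key step)**
Reactants: 8 (3S,5R)-3,5-dimethyl-13-phenyltridecanoic acid; 12 (2R)-2-tert-butyl-6-methyl-4H-1,3-dioxin-4-one
Product: 13 (2R,6S)-2-tert-butyl-6-[(2S,4R)-2,4-dimethyl-12-phenyldodecyl]-6-methyl-1,3-dioxan-4-one
Conditions: 2,4,5,6-tetra(carbazol-9-yl)isophthalonitrile (4CzIPN, 2 mol %), Cs2CO3 (20 mol %), 12 (3 equiv), DMF, 456 nm LEDs, 25 °C
Reagents that add atoms: none
Why: Proposed new method: the excited photocatalyst oxidises the carboxylate of 8, loss of CO2 gives the primary C1' radical, and this adds (Giese-type) to C6 of the β-alkoxy enoate 12 on the face anti to tert-butyl, the face cuprates already use because C6 is pyramidalised away from that group; the α-acyl radical is then reduced by the photocatalyst radical anion and protonated by more 8, so the fully substituted C–O centre (6S, later C5) is set by the acetal centre that the bought carbinol created; the closest known reactions are photoredox decarboxylative Giese additions of alkyl carboxylic acids to enoates and to β-oxygenated enones such as chromones, and the cuprate conjugate addition to this same dioxinone.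

**Step 7**
Reactants: 13 (2R,6S)-2-tert-butyl-6-[(2S,4R)-2,4-dimethyl-12-phenyldodecyl]-6-methyl-1,3-dioxan-4-one
Product: 15 (4S,6S,8R)-4,6,8-trimethyl-16-phenylhexadecane-2,4-diol, via hydroxy ketone 14 (not isolated)
Conditions: MeLi (1.2 equiv), THF, −78 °C; then MeOH, NaBH4, −78 to 0 °C
Reagents that add atoms: methyllithium, [Li]C
Why: 1,2-addition of MeLi to the lactone carbonyl gives a tetrahedral alkoxide that survives at −78 °C and collapses on protonation to the β-hydroxy methyl ketone with loss of pivalaldehyde, and borohydride reduction then gives the diol; the tertiary carbinol (4S) is untouched, and the new secondary carbinol forms as both epimers, which is harmless because it is oxidised again in step 10.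

**Step 8**
Reactants: 15 (4S,6S,8R)-4,6,8-trimethyl-16-phenylhexadecane-2,4-diol
Product: 17 (2S)-2-[(2S,4R)-2,4-dimethyl-12-phenyldodecyl]-2,4-dimethyloxetane, via mesylate 16 (not isolated)
Conditions: MsCl (1.05 equiv), Et3N, CH2Cl2, −20 °C; then KOt-Bu, THF, 0 °C to rt
Reagents that add atoms: methanesulfonyl chloride, CS(=O)(=O)Cl (retained in 16 only)
Why: selective sulfonylation of the secondary hydroxyl and intramolecular Williamson etherification (4-exo-tet) by the tertiary alkoxide close the oxetane without breaking the tertiary C–O bond, so that centre stays (S).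

**Step 9**
Reactants: 17 (2S)-2-[(2S,4R)-2,4-dimethyl-12-phenyldodecyl]-2,4-dimethyloxetane
Product: 18 (4R,6S,8R)-4-hydroperoxy-4,6,8-trimethyl-16-phenylhexadecan-2-ol
Conditions: H2O2 (anhydrous, 2 M in Et2O, 10 equiv), TMSOTf (0.2 equiv), Et2O, −78 to −30 °C
Reagents that add atoms: hydrogen peroxide, OO
Why: the Lewis acid-activated oxetane is opened by H2O2 at its tertiary carbon in an SN2-like (tight ion pair) substitution with inversion, as known for 2,2-disubstituted oxetanes, which turns the (S)-ether centre into the (R)-tertiary hydroperoxide (C5 of the target).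

**Step 10**
Reactants: 18 (4R,6S,8R)-4-hydroperoxy-4,6,8-trimethyl-16-phenylhexadecan-2-ol
Product: 20 (5R)-5-[(2S,4R)-2,4-dimethyl-12-phenyldodecyl]-3,5-dimethyl-1,2-dioxolan-3-ol, via hydroperoxy ketone 19 (not isolated)
Conditions: Dess–Martin periodinane, pyridine, CH2Cl2, 0 °C
Reagents that add atoms: none
Why: Dess–Martin oxidation of the secondary alcohol gives the β-hydroperoxy ketone, which closes spontaneously to the five-membered peroxyhemiketal; C5 is untouched and the hemiketal carbon is an equilibrating anomeric mixture that becomes planar in step 11.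

**Step 11**
Reactants: 20 (5R)-5-[(2S,4R)-2,4-dimethyl-12-phenyldodecyl]-3,5-dimethyl-1,2-dioxolan-3-ol
Product: 21 2-[(3R,5R)-5-[(2S,4R)-2,4-dimethyl-12-phenyldodecyl]-3,5-dimethyl-1,2-dioxolan-3-yl]acetic acid
Conditions: CH2=C(OSiMe3)2 (3 equiv), TMSOTf (0.2 equiv), CH2Cl2, −78 °C; aqueous work-up; silica gel chromatography
Reagents that add atoms: 1,1-bis(trimethylsilyloxy)ethene, C=C(O[Si](C)(C)C)O[Si](C)(C)C
Why: in situ silylation and ionisation give the dioxolan-3-yl peroxycarbenium ion, which the ketene acetal traps (Mukaiyama-type peroxyketal substitution) to form the C3–CH2CO2H bond; C3 is set only by 1,3-induction from C5, whose CH3 and CH2R groups differ little, so roughly 1:1 of the (3R) target and its (3S) epimer is expected (the model of attack anti to the larger C5 group slightly favours the epimer) and the two ring diastereomers are separated by chromatography.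

**Compound list**
1 | (8-bromooctyl)benzene | BrCCCCCCCCc1ccccc1 | starting material
2 | (R)-β-butyrolactone, (4R)-4-methyloxetan-2-one | C[C@@H]1CC(=O)O1 | starting material
3 | (8-phenyloctyl)magnesium bromide | Br[Mg]CCCCCCCCc1ccccc1 | intermediate
4 | (3R)-3-methyl-11-phenylundecanoic acid | C[C@H](CCCCCCCCc1ccccc1)CC(=O)O | intermediate
5 | [(9R)-10-iodo-9-methyldecyl]benzene | C[C@H](CCCCCCCCc1ccccc1)CI | intermediate
6 | (S)-β-butyrolactone, (4S)-4-methyloxetan-2-one | C[C@H]1CC(=O)O1 | starting material
7 | [(2R)-2-methyl-10-phenyldecyl]magnesium iodide | C[C@H](CCCCCCCCc1ccccc1)C[Mg]I | intermediate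
8 | (3S,5R)-3,5-dimethyl-13-phenyltridecanoic acid | C[C@H](CCCCCCCCc1ccccc1)C[C@H](C)CC(=O)O | intermediate
9 | (R)-3-hydroxybutanoic acid | C[C@@H](O)CC(=O)O | starting material
10 | (2R,6R)-2-tert-butyl-6-methyl-1,3-dioxan-4-one | C[C@@H]1CC(=O)O[C@H](C(C)(C)C)O1 | intermediate
11 | (2S)-6-bromo-2-tert-butyl-6-methyl-1,3-dioxan-4-one (C6 epimers; acetal centre spatially unchanged) | CC1(Br)CC(=O)O[C@H](C(C)(C)C)O1 | intermediate
12 | (2R)-2-tert-butyl-6-methyl-4H-1,3-dioxin-4-one | CC1=CC(=O)O[C@H](C(C)(C)C)O1 | intermediate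
13 | (2R,6S)-2-tert-butyl-6-[(2S,4R)-2,4-dimethyl-12-phenyldodecyl]-6-methyl-1,3-dioxan-4-one | C[C@H](CCCCCCCCc1ccccc1)C[C@H](C)C[C@@]1(C)CC(=O)O[C@H](C(C)(C)C)O1 | intermediate
14 | (4S,6S,8R)-4-hydroxy-4,6,8-trimethyl-16-phenylhexadecan-2-one | C[C@H](CCCCCCCCc1ccccc1)C[C@H](C)C[C@](C)(O)CC(C)=O | intermediate
15 | (4S,6S,8R)-4,6,8-trimethyl-16-phenylhexadecane-2,4-diol (both C2 epimers) | C[C@H](CCCCCCCCc1ccccc1)C[C@H](C)C[C@](C)(O)CC(C)O | intermediate
16 | (4S,6S,8R)-4-hydroxy-4,6,8-trimethyl-16-phenylhexadecan-2-yl methanesulfonate (both C2 epimers) | C[C@H](CCCCCCCCc1ccccc1)C[C@H](C)C[C@](C)(O)CC(C)OS(C)(=O)=O | intermediate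
17 | (2S)-2-[(2S,4R)-2,4-dimethyl-12-phenyldodecyl]-2,4-dimethyloxetane (both C4 epimers) | C[C@H](CCCCCCCCc1ccccc1)C[C@H](C)C[C@@]1(C)CC(C)O1 | intermediate
18 | (4R,6S,8R)-4-hydroperoxy-4,6,8-trimethyl-16-phenylhexadecan-2-ol (both C2 epimers) | C[C@H](CCCCCCCCc1ccccc1)C[C@H](C)C[C@@](C)(OO)CC(C)O | intermediate
19 | (4R,6S,8R)-4-hydroperoxy-4,6,8-trimethyl-16-phenylhexadecan-2-one | C[C@H](CCCCCCCCc1ccccc1)C[C@H](C)C[C@@](C)(OO)CC(C)=O | intermediate
20 | (5R)-5-[(2S,4R)-2,4-dimethyl-12-phenyldodecyl]-3,5-dimethyl-1,2-dioxolan-3-ol (both C3 anomers) | C[C@H](CCCCCCCCc1ccccc1)C[C@H](C)C[C@]1(C)CC(C)(O)OO1 | intermediate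
21 | 2-[(3R,5R)-5-[(2S,4R)-2,4-dimethyl-12-phenyldodecyl]-3,5-dimethyl-1,2-dioxolan-3-yl]acetic acid | C[C@H](CCCCCCCCc1ccccc1)C[C@H](C)C[C@]1(C)C[C@](C)(CC(=O)O)OO1 | target

**Step count and risks**
Total steps: 11 (steps 4 and 5 are a two-step branch to the dioxinone). Longest linear sequence: 9 steps (1–3, then 6–11) from (8-bromooctyl)benzene.

Step 6 (the proposed new step) may fail because a primary alkyl radical adds slowly to a β-alkoxy, β,β-disubstituted acceptor and can be reduced or dimerise first. The fallback uses known chemistry and runs from 8 to 13. The decarboxylative iodination of step 2 (PhI(OAc)2, I2, hν) converts 8 into [(9R,11S)-12-iodo-9,11-dimethyldodecyl]benzene F1. Magnesium in Et2O gives [(2S,4R)-2,4-dimethyl-12-phenyldodecyl]magnesium iodide F2. Copper-mediated conjugate addition of F2 to 12 (CuBr·SMe2, THF, −78 °C) is the documented organocopper mode of this dioxinone and also enters trans to tert-butyl, giving 13.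

Step 10 may fail because the free tertiary hydroperoxide can react with the periodinane or rearrange. The fallback runs from 18 to 20 with a protecting-group detour. 2-Methoxypropene with pyridinium p-toluenesulfonate at −20 °C caps the hydroperoxide as (4R,6S,8R)-4-[(2-methoxypropan-2-yl)peroxy]-4,6,8-trimethyl-16-phenylhexadecan-2-ol F3. Dess–Martin oxidation then gives (4R,6S,8R)-4-[(2-methoxypropan-2-yl)peroxy]-4,6,8-trimethyl-16-phenylhexadecan-2-one F4. Aqueous acetic acid in THF removes the peroxyketal, and the freed hydroperoxy ketone closes to 20.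

Step 11 may fail to give a useful share of the (3R) epimer, or the hemiketal may not ionise cleanly with the free-acid ketene acetal. The fallback runs from 20 to 21 and makes the C3 centre recyclable:
- Acetylation (Ac2O, pyridine, DMAP) gives (5R)-5-[(2S,4R)-2,4-dimethyl-12-phenyldodecyl]-3,5-dimethyl-1,2-dioxolan-3-yl acetate F5.
- TiCl4 with 1-methoxy-1-(trimethylsilyloxy)ethene at −78 °C gives methyl 2-[(3R,5R)-5-[(2S,4R)-2,4-dimethyl-12-phenyldodecyl]-3,5-dimethyl-1,2-dioxolan-3-yl]acetate F6 and its epimer methyl 2-[(3S,5R)-5-[(2S,4R)-2,4-dimethyl-12-phenyldodecyl]-3,5-dimethyl-1,2-dioxolan-3-yl]acetate F7, which are separated.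
- F7 is re-equilibrated with catalytic KOt-Bu in THF at 0 °C by retro-oxa-Michael and oxa-Michael reclosure through methyl (2E,5R,7S,9R)-5-hydroperoxy-3,5,7,9-tetramethyl-17-phenylheptadec-2-enoate F8, and is recycled. C5 is not touched.
- LiOH in THF/H2O at 0 °C converts F6 into 21.

**Further compounds**
F1 | step 6 | [(9R,11S)-12-iodo-9,11-dimethyldodecyl]benzene | C[C@H](CCCCCCCCc1ccccc1)C[C@H](C)CI
F2 | step 6 | [(2S,4R)-2,4-dimethyl-12-phenyldodecyl]magnesium iodide | C[C@H](CCCCCCCCc1ccccc1)C[C@H](C)C[Mg]I
F3 | step 10 | (4R,6S,8R)-4-[(2-methoxypropan-2-yl)peroxy]-4,6,8-trimethyl-16-phenylhexadecan-2-ol | C[C@H](CCCCCCCCc1ccccc1)C[C@H](C)C[C@@](C)(OOC(C)(C)OC)CC(C)O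
F4 | step 10 | (4R,6S,8R)-4-[(2-methoxypropan-2-yl)peroxy]-4,6,8-trimethyl-16-phenylhexadecan-2-one | C[C@H](CCCCCCCCc1ccccc1)C[C@H](C)C[C@@](C)(OOC(C)(C)OC)CC(C)=O
F5 | step 11 | (5R)-5-[(2S,4R)-2,4-dimethyl-12-phenyldodecyl]-3,5-dimethyl-1,2-dioxolan-3-yl acetate | C[C@H](CCCCCCCCc1ccccc1)C[C@H](C)C[C@]1(C)CC(C)(OC(C)=O)OO1
F6 | step 11 | methyl 2-[(3R,5R)-5-[(2S,4R)-2,4-dimethyl-12-phenyldodecyl]-3,5-dimethyl-1,2-dioxolan-3-yl]acetate | C[C@H](CCCCCCCCc1ccccc1)C[C@H](C)C[C@]1(C)C[C@](C)(CC(=O)OC)OO1
F7 | step 11 | methyl 2-[(3S,5R)-5-[(2S,4R)-2,4-dimethyl-12-phenyldodecyl]-3,5-dimethyl-1,2-dioxolan-3-yl]acetate | C[C@H](CCCCCCCCc1ccccc1)C[C@H](C)C[C@]1(C)C[C@@](C)(CC(=O)OC)OO1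
F8 | step 11 | methyl (2E,5R,7S,9R)-5-hydroperoxy-3,5,7,9-tetramethyl-17-phenylheptadec-2-enoate | C[C@H](CCCCCCCCc1ccccc1)C[C@H](C)C[C@@](C)(OO)C/C(C)=C/C(=O)OC
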